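All runs are calculated for substances that don't exist; scatter was added.

**Counting turnovers.** Target is what I count, as a fraction of the starting material charged, and both earlier runs rise along straight lines within their scatter.

in all of them: starting material 0.050 M
- maple: second substrate 1 equiv; free enzyme 0.049 mol%; added ligand 9 µM; temperature 2 °C; run made earlier
- ash: second substrate 1 equiv; free enzyme 0.077 mol%; added ligand 9 µM; temperature 19 °C; run made earlier
- summer: second substrate 1.00 equiv; free enzyme 0.035 mol%; added ligand 9.0 µM; temperature −5 °C; time 20 min
- noon: second substrate 1.00 equiv; free enzyme 0.035 mol%; added ligand 9.0 µM; temperature 25 °C; time 20 min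
- spring: second substrate 1.00 equiv; free enzyme 0.035 mol%; added ligand 9.0 µM; temperature 10 °C; time 20 min

- maple (time / min: target / %): 2.00: 0.8; 4.00: 2.3; 6.00: 1.9; 12.0: 5.4; 25.0: 10.6
- ash (time / min: target / %): 0.667: 2.8; 2.00: 7.1; 4.00: 16.6; 5.00: 20.0; 8.00: 31.5

(scatter of a reading: 0.5 percentage points)



- the flask with the highest amount of target, in percent of the starting material charged ("all alike" if they lie within 1.5 percentage points) (summer / noon / spring / all alike)
- final target, as a percentage of the starting material charged, in summer
- final target, as a percentage of the starting material charged, in noon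
- final target, as a percentage of the starting material charged, in spring

**Maple against ash.** These flasks hold the same amounts of starting material, second substrate and added ligand, yet ash reaches 31.5% after 8.00 min and maple 10.6% after 25.0 min. Ash holds more free enzyme, so I divide the last reading by loading and time. Maple then gives 8.65 min⁻¹ and ash 51.1 min⁻¹. This is the turnover rate, the field's turnover frequency: target made per minute per enzyme charged. Ash turns faster by a factor of 5.91, and with loading and time divided out, the temperature step is what differs between the two. Read as an Arrhenius line, that factor gives an apparent energy of 69.8 kJ mol⁻¹, a reading that carries the scatter.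

**The zero.** Summer, spring and noon share a loading of 0.035 mol% and a time of 20 min. At maple's turnover rate each gets 6.06%, and that is the zero of my scale. The line moves the rate to 3.90 min⁻¹ in summer, 20.5 min⁻¹ in spring and 91.2 min⁻¹ in noon. I therefore reckon 2.73%, 14.4% and 63.8%.

**The forecast.** It names noon, with 2.6% in summer, 14% in spring and 57% in noon. Its noon figure stands below mine, and it says of that flask that “substrate depletion or enzyme deactivation probably trims the yield”.

**What held.** Summer gives 2.35%, spring 14.2% and noon 58.3%, the most, so the forecast stands.

    starting material + free enzyme ⇌ complex A (K = 160 M⁻¹, k = 70000 M⁻¹ min⁻¹, Ea = 45.0 kJ mol⁻¹, ΔH = 31.0 kJ mol⁻¹)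
    free enzyme + added ligand ⇌ idle complex, settled at all times (K = 72000 M⁻¹, ΔH = 12.0 kJ mol⁻¹)
    complex A → free enzyme + target (k = 140 min⁻¹, Ea = 63.0 kJ mol⁻¹)
    free enzyme → unfolded enzyme (k = 0.00330 min⁻¹, Ea = 226 kJ mol⁻¹)
    complex B → free enzyme + second product (k = 100 min⁻¹, Ea = 69.0 kJ mol⁻¹)
    second substrate + free enzyme ⇌ complex B (K = 25.0 M⁻¹, k = 17000 M⁻¹ s⁻¹, Ea = 29.0 kJ mol⁻¹, ΔH = −2.00 kJ mol⁻¹)
    (constants at 25 °C)

Noon ran at 83.3 min⁻¹, and its unfolded enzyme stood at 0.973%. Without temperature acting on complex A's turning into free enzyme and target, noon minus summer shrinks from 56 percentage points to 1.8 points, the largest single effect. Spring's neighbour charged with 0.013 M keeps loading and time, yet turns at 12.4 min⁻¹ against spring's 20.3 min⁻¹, with complex A at 33.0% of the catalyst against 54.2%.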